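Substrate, target and over-reaction product together hold the charge through the earlier runs, and coupling partner goes one for one with substrate: the north-west run, given 0.50 equiv of partner, stands at 50% substrate after 15.0 min.

| flask | substrate | coupling partner | free catalyst | temperature | remark | time |
|---|---|---|---|---|---|---|
| north-west | 0.50 mM | 0.50 equiv | 1 mol% | 88 °C | run made earlier |  |
| north | 0.50 mM | 2 equiv | 1 mol% | 104 °C | run made earlier |  |
| south-west | 1 mM | 1 equiv | 1 mol% | 88 °C | run made earlier |  |
| violet | 0.50 mM | 1.00 equiv | 1 mol% | 110 °C |  | 12 min |
| teal | 0.50 mM | 1.00 equiv | 1 mol% | 80 °C |  | 12 min |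
| red | 0.50 mM | 1.00 equiv | 1 mol% | 95 °C |  | 12 min |

| run | time / min | over-reaction product / % | target / % | substrate / % |
|---|---|---|---|---|
| north-west | 1.00 | 11 | 5 | 80 |
| north-west | 2.00 | 23 | 2 | 75 |
| north-west | 2.50 | 28 | 1 | 71 |
| north-west | 4.00 | 37 | 1 | 66 |
| north-west | 6.00 | 42 | 0 | 58 |
| north-west | 10.0 | 49 | 0 | 54 |
| north-west | 15.0 | 50 | 2 | 50 |
| north | 0.667 | 43 | 4 | 51 |
| north | 1.33 | 68 | 0 | 31 |
| north | 2.00 | 76 | 1 | 18 |
| north | 2.50 | 87 | 0 | 15 |
| north | 3.00 | 88 | 4 | 11 |
| north | 4.00 | 96 | 0 | 9 |
| north | 5.00 | 95 | 0 | 4 |
| south-west | 3.00 | 77 | 1 | 18 |
| south-west | 6.00 | 88 | 0 | 14 |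
| south-west | 8.00 | 93 | 0 | 7 |
| south-west | 12.0 | 96 | 2 | 5 |
| south-west | 15.0 | 97 | 1 | 3 |

(scatter of a reading: 1.5 percentage points)

* which of these there is most of at the end, counted by the substrate in it, violet (substrate / target / over-reaction product)
* which of these there is most of at the end, counted by the substrate in it, teal (substrate / target / over-reaction product)
* which of these there is most of at the end, counted by the substrate in it, red (substrate / target / over-reaction product)
* how much there is at the end of the one of these that leads, in percent of the substrate charged: violet
* how much there is at the end of the one of these that leads, in percent of the substrate charged: teal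
* how much there is at the end of the one of these that leads, in percent of the substrate charged: red



Target reads no higher than 5%, so over-reaction product is the charge minus the substrate, to within a few points. We count turnovers. At 1 mol% of free catalyst, one percent of the charge consumed is one turnover, so with equal charges the starting slope of substrate, in charges per minute, works as a clock. Clock times time is the count, and the fraction of substrate left is one over one plus the count. With unequal charges the gap between substrate and partner holds, and their ratio moves exponentially at clock times gap.

The north-west run, at 71% substrate after 2.50 min, gives a clock of 0.420 min⁻¹ at 88 °C. The north run, at 18% after 2.00 min, gives 0.594 min⁻¹ at 104 °C. The south-west run has twice the charge and therefore twice the catalyst; dividing its clock by the square of that factor gives 0.415 min⁻¹, which agrees with the north-west run.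

A straight line between the two temperatures gives red's clock, its starting slope of substrate in charges per minute, as 0.496 min⁻¹. So red's curve starts at 49.6 min⁻¹, counted in turnovers. We reckon substrate and over-reaction product in red crossing at half the charge after 2.02 min, and a quarter of red's substrate left at 6.05 min. Red's curve then flattens towards the full charge, and we reckon 85.6% over-reaction product at 12 min. Stretched past the runs on either side, the same line gives teal 80.0% and violet 88.8%. Over-reaction product leads in each, even in teal.

The forecast says “Over-reaction product leads in all three.” and prints 87% for violet, 80% for teal and 85% for red, lower than ours at violet. The flasks give over-reaction product 87.2% in violet, 81.4% in teal and 85.4% in red.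

    substrate + coupling partner + free catalyst ⇌ target + free catalyst, rate k1*[substrate]*[coupling partner]*[free catalyst] forward; the back reaction follows from the equilibrium constant (K = 2200 M⁻¹, k = 3.20 × 10⁶ M⁻² s⁻¹, Ea = 13.0 kJ mol⁻¹, ΔH = −46.0 kJ mol⁻¹)
    free catalyst → spent catalyst (k = 1.20 × 10⁻⁵ s⁻¹, Ea = 119 kJ mol⁻¹)
    target → over-reaction product (k = 0.0320 s⁻¹, Ea = 96.0 kJ mol⁻¹)
    (constants at 80 °C)

 Now take red with 0.400 equiv of partner, which makes partner the limiting reagent. The gap is 60.0% of the charge, so red's clock leaves about 1.69% of the partner's own charge, and the flask shows 1.74%. That reckoning puts over-reaction product at 39.3%. In that flask substrate leads at 60.7%, and over-reaction product stands at 39.3%.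

The readings come from a simulation from invented constants, noise included.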